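In ring B the C5=C6 alkene and the C9-C10 edge flank the ring-fusion methine C1. An added C9=C10 alkene makes ring B a skipped cycloheptadiene, the product pattern of a cis-divinylcyclopropane Cope rearrangement. The plan therefore cuts C7-C8 and reconnects C5-C10. The precursor is a bicyclo[3.1.0]hexane (ring A plus C10) with a Z-enoate arm on C5 and, cis to it, a vinyl arm on C10. Heating closes ring B, leaves C5=C6 in place and writes the enoate geometry into C7, all in one operation. C1' and C4 come from face-selective alkylation of an enantioenriched dihydrocoumarin. Two aryl bromines ride along as formyl placeholders.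

Key step: step 16

Numbering: ring A = C1-C2-C3-C4-C5; ring B = C1-C5-C6-C7-C8-C9-C10; C1' = benzylic CH on C4; C11 = carbinol carbon on C7; C6 is the ester carbon in 10 to 19. The α face carries H1, the C7 side chain and the C1' branch on C4 in 29. The β face carries the C4 methyl, H7 and the C10 methyl.

Assumption: (S)-DTBM-SEGPHOS is taken to give (R)-5. If the copper hydride shows the opposite sense, the (R)-ligand is used and nothing else changes.

Remark: in 22 the two arms are cis, the C10 methyl is endo, and the Z ester maps onto the α side chain at C7 of 29. The aryl bromines replace a late electrophilic formylation, which the tertiary alcohol and C5=C6 would not tolerate.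

Step 1
Reactants: 1 3,5-dimethoxyphenol; 2 ethyl 5-methyl-3-oxohexanoate
Product: 3 4-isobutyl-5,7-dimethoxycoumarin
Conditions: MeSO3H, 0 °C to rt
Reagents that add atoms: none
Why: Pechmann condensation of an activated phenol whose two ortho positions are equivalent should give a single coumarin that already joins the arene, C1' and the isobutyl group.

Step 2
Reactants: 3 4-isobutyl-5,7-dimethoxycoumarin
Product: 5 (4R)-4-isobutyl-5,7-dimethoxychroman-2-one, via boron enolate 4 (not isolated)
Conditions: CuCl (5 mol %), NaOt-Bu (5 mol %), (S)-DTBM-SEGPHOS (5 mol %), pinacolborane (1.3 equiv), toluene, rt; then aq NH4Cl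
Reagents that add atoms: none
Why: Ligand-controlled asymmetric conjugate reduction (copper hydride 1,4-hydroboration of a 4-substituted coumarin) adds hydride to one face of C1' and so sets this centre, while the carbonyl group rests as boron enolate 4 until work-up and cannot be reduced further.

Step 3
Reactants: 5 (4R)-4-isobutyl-5,7-dimethoxychroman-2-one
Product: 6 (3R,4R)-4-isobutyl-5,7-dimethoxy-3-methylchroman-2-one (methyl trans to isobutyl)
Conditions: LiN(i-Pr)2, THF, -78 °C; MeI
Reagents that add atoms: iodomethane CI
Why: Lactone enolate alkylation with the most reactive alkyl halide, methyl entering anti to the isobutyl group, although this centre is planarised again in step 4 so that only clean monomethylation matters.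

Step 4
Reactants: 6 (3R,4R)-4-isobutyl-5,7-dimethoxy-3-methylchroman-2-one
Product: 7 (3R,4S)-4-isobutyl-5,7-dimethoxy-3-methyl-3-(prop-2-ynyl)chroman-2-one (methyl cis and propargyl trans to isobutyl)
Conditions: KN(SiMe3)2, THF, -78 °C; propargyl bromide, -78 to -20 °C
Reagents that add atoms: propargyl bromide C#CCBr
Why: Diastereoselective alkylation of the fully substituted lactone enolate with an activated halide creates quaternary C4, since the isobutyl group on C1' is forced pseudoaxial by the neighbouring aryl methoxy group and shields one face, so that the propargyl unit (future C3, C2 and C1) enters anti to it and the methyl group ends cis to it, as 29 requires.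

Step 5
Reactants: 7 quaternary lactone
Product: 10 phenolic methyl ester (C5H2-C6O2Me on C4), via dibromo enolate 8 (not isolated), via lithium ynolate 9 (not isolated)
Conditions: CH2Br2, lithium 2,2,6,6-tetramethylpiperidide, THF, -90 °C; n-BuLi, -78 °C to rt; HCl/MeOH, 0 °C to rt
Reagents that add atoms: dibromomethane BrCBr; methanol CO
Why: Kowalski ester homologation, in which LiCHBr2 is acylated by the activated aryl lactone, bromine-lithium exchange on 8 triggers a 1,2-shift of C4 with retention of configuration to ynolate 9, and acidic methanol converts the derived ketene into the C5H2-C6O2Me unit and frees the phenol.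

Step 6
Reactants: 10 phenolic methyl ester
Product: 11 2,4,6-trimethoxyphenyl methyl ester
Conditions: MeI, K2CO3, DMF, rt
Reagents that add atoms: iodomethane CI
Why: Williamson ether synthesis on the only acidic OH group gives the symmetric trimethoxyaryl unit and leaves ester and alkyne alone.

Step 7
Reactants: 11 2,4,6-trimethoxyphenyl methyl ester
Product: 12 3,5-dibromo-2,4,6-trimethoxyphenyl methyl ester
Conditions: NBS (2.1 equiv), MeCN, 0 °C, dark
Reagents that add atoms: N-bromosuccinimide O=C1CCC(=O)N1Br
Why: Electrophilic aromatic bromination of a 1,3,5-trialkoxybenzene is far faster than any reaction of NBS with the terminal alkyne and fills the only two free ring positions, which turns them into masked formyl groups and removes every aryl C-H bond before the carbene step.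

Step 8
Reactants: 12 dibromoaryl alkyne ester
Product: 14 C1 aldehyde ester, via alkenylborane 13 (not isolated)
Conditions: Cy2BH (from BH3·SMe2 and cyclohexene), THF, 0 °C; then 30% H2O2, pH 7 phosphate buffer, 0 °C to rt
Reagents that add atoms: hydrogen peroxide OO
Why: Anti-Markovnikov hydroboration of the terminal alkyne with a bulky dialkylborane stops at monoadduct 13, and buffered peroxide oxidation then gives the C1 aldehyde without touching the methyl ester.

Step 9
Reactants: 14 C1 aldehyde ester
Product: 15 (E)-enal ester (C1=C10 with C10 methyl and C9 formyl)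
Conditions: Ph3P=C(CH3)CHO, toluene, 90 °C
Reagents that add atoms: 2-(triphenylphosphoranylidene)propanal CC(C=O)=P(c1ccccc1)(c1ccccc1)c1ccccc1
Why: Wittig olefination with a stabilised ylide should give the E trisubstituted enal, which places C2 cis to the C10 methyl group exactly as the cyclopropane of step 12 needs.

Step 10
Reactants: 15 (E)-enal ester
Product: 16 (E)-diene ester (C1=C10-C9=C8)
Conditions: Ph3PCH3Br, KN(SiMe3)2, THF, -78 to 0 °C
Reagents that add atoms: methyltriphenylphosphonium bromide C[P+](c1ccccc1)(c1ccccc1)c1ccccc1.[Br-]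
Why: Wittig methylenation of the enal carbonyl is fast at low temperature, keeps the E alkene and the methyl ester intact and completes the diene.

Step 11
Reactants: 16 (E)-diene ester
Product: 18 α-diazo ester (diazo group on C5), via trifluoroacetyl ester 17 (not isolated)
Conditions: LiN(SiMe3)2, THF, -78 °C; CF3CO2CH2CF3; then MsN3, Et3N, MeCN-H2O, rt
Reagents that add atoms: mesyl azide CS(=O)(=O)N=[N+]=[N-]
Why: Detrifluoroacetylative diazo transfer (a Regitz-type transfer to an ester activated in the flask as 17) acts at C5, the only enolisable position, under conditions that the diene and the aryl bromides tolerate.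

Step 12
Reactants: 18 α-diazo ester
Product: 19 methyl bicyclo[3.1.0]hexane-1-carboxylate (ring A plus C10; C10 methyl endo, vinyl exo and cis to the ester; cyclopropane on the β face)
Conditions: Cu(acac)2 (5 mol %), 1,2-dichloroethane, 80 °C, slow addition of 18
Reagents that add atoms: none
Why: Copper-carbene intramolecular cyclopropanation closes ring A and the three-membered ring by a stereospecific syn addition, so the E alkene puts the C10 methyl endo and the vinyl exo, while C4 chooses the face because its bulky C1' branch prefers to lie next to the flat small ester and not next to the metal and the incoming C10, and copper instead of rhodium suppresses 1,5 C-H insertion at the isobutyl methine.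

Step 13
Reactants: 19 bicyclic ester
Product: 20 bicyclic primary alcohol (C6H2OH on C5)
Conditions: i-Bu2AlH (2.5 equiv), CH2Cl2, -78 to 0 °C; Rochelle salt work-up
Reagents that add atoms: none
Why: Hydride reduction of the only ester to the primary alcohol leaves the vinylcyclopropane and the aryl bromides untouched.

Step 14
Reactants: 20 bicyclic primary alcohol
Product: 21 bicyclic carbaldehyde (C6HO on C5, cis to the vinyl group)
Conditions: Dess-Martin periodinane, CH2Cl2, 0 °C; used at once
Reagents that add atoms: none
Why: Dess-Martin oxidation is neutral, fast and cold, which matters because a cis-2-vinylcyclopropanecarbaldehyde can drift by a reversible retro-Claisen valence isomerisation if it is stored or warmed.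

Step 15
Reactants: 21 bicyclic carbaldehyde
Product: 22 cis-divinylcyclopropane with the Z-enoate arm on C5
Conditions: (CF3CH2O)2P(O)CH2CO2Me, KN(SiMe3)2, 18-crown-6, THF, -78 °C; work-up and storage below 25 °C
Reagents that add atoms: methyl bis(2,2,2-trifluoroethyl)phosphonoacetate COC(=O)CP(=O)(OCC(F)(F)F)OCC(F)(F)F
Why: Still-Gennari olefination, in which fast and irreversible collapse of the kinetic adduct of the electron-poor phosphonate gives the Z-enoate, the methyl ester being the smallest carboxyl group that can later sit inside the rearrangement.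

Step 16
Reactants: 22 cis-divinylcyclopropane with the Z-enoate arm
Product: 23 hydroazulene diene ester (C5=C6, C9=C10, ester α on C7)
Conditions: toluene (0.02 M, degassed), BHT (5 mol %), sealed tube, 110 °C, raised to 130 °C only if conversion demands it
Reagents that add atoms: none
Why: This is a concerted [3,3]-sigmatropic shift, the divinylcyclopropane-cycloheptadiene Cope rearrangement known for 1-alkenyl-6-vinylbicyclo[3.1.0]hexanes, in which the strained C5-C10 bond opens while C7-C8 forms. Ring B closes by this pericyclic ring expansion through a boat transition state that the cis-fused cyclopropane imposes, both arms tucking over the C1 corner, which offers them nothing larger than H1 since C2 is tied back into ring A on the far face. C7 is the one new stereocentre and is dictated solely by the alkene geometry: the Z ester points into the boat, ends on the same face of ring B as H1 and therefore trans to C2, so H1 and H7 come out trans, whereas an E ester would give the epimer. C1 keeps its configuration, and C5 and C10 become the sp2 carbons of C5=C6 and C9=C10. The step needs the concerted path to outrun C5-C10 homolysis, which would scramble the enoate geometry. Quaternary C4 helps by pushing the C5 arm into the reactive s-cis rotamer, and no cis alkyl C-H is placed for a homodienyl hydrogen shift.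

Step 17
Reactants: 23 hydroazulene diene ester
Product: 25 tertiary carbinol (C11 on C7), via methyl ketone 24 (not isolated)
Conditions: CeCl3 (4 equiv, dried), MeLi (4 equiv), THF, -78 °C; then 23, -78 to -20 °C; aq NH4Cl
Reagents that add atoms: methyllithium [Li]C
Why: Double organocerium addition to the ester, the weakly basic reagent adding faster than it enolises, so that the acidic allylic C7-H of 23 and 24 is neither epimerised nor lost to conjugation and the aryl bromides see no free alkyllithium.

Step 18
Reactants: 25 tertiary carbinol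
Product: 26 C9,C10-dihydro carbinol (C10 methyl β)
Conditions: [Ir(cod)(PCy3)(py)]PF6 (5 mol %), H2 (1 atm), CH2Cl2, 0 °C to rt
Reagents that add atoms: none
Why: Hydroxyl-directed homogeneous hydrogenation, in which the cationic iridium centre binds the C11 hydroxyl and delivers hydrogen to the α face of C9=C10 and so sets C10 with its methyl group β, while C5=C6 is left alone because its α face is covered by the C1' branch on the adjacent quaternary C4.

Step 19
Reactants: 26 C9,C10-dihydro carbinol
Product: 28 tri-O-methyl dialdehyde, via dilithioarene alkoxide 27 (not isolated)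
Conditions: t-BuLi (5.5 equiv), THF-Et2O, -78 °C; DMF, -78 to 0 °C; aq NH4Cl
Reagents that add atoms: N,N-dimethylformamide CN(C)C=O
Why: Double bromine-lithium exchange followed by Bouveault formylation installs both aldehydes under basic conditions that spare the tertiary alcohol (held as its alkoxide) and C5=C6, each aryllithium being stabilised by two flanking methoxy groups.

Step 20
Reactants: 28 tri-O-methyl dialdehyde
Product: 29 (-)-macrocarpal D
Conditions: 4-MeC6H4SLi (from 4-methylbenzenethiol and n-BuLi, excess), HMPA-toluene, 110 °C; then dilute HCl, 0 °C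
Reagents that add atoms: none
Why: Nucleophilic aryl methyl ether cleavage (SN2 attack of thiolate on the methyl groups) is eased because every departing phenoxide is conjugated to a formyl group, and it avoids the Lewis acids that would ionise the tertiary alcohol or shift C5=C6.

Compound list
1 | 3,5-dimethoxyphenol | COc1cc(O)cc(OC)c1 | starting material
2 | ethyl 5-methyl-3-oxohexanoate | CCOC(=O)CC(=O)CC(C)C | starting material
3 | 4-isobutyl-5,7-dimethoxycoumarin | CC(C)CC1=CC(=O)Oc2cc(OC)cc(OC)c21 | intermediate
4 | pinacolboryl enolate of 5 | CC(C)C[C@@H]1C=C(OB2OC(C)(C)C(C)(C)O2)Oc2cc(OC)cc(OC)c21 | intermediate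
5 | (4R)-4-isobutyl-5,7-dimethoxychroman-2-one | CC(C)C[C@@H]1CC(=O)Oc2cc(OC)cc(OC)c21 | intermediate
6 | (3R,4R)-4-isobutyl-5,7-dimethoxy-3-methylchroman-2-one | CC(C)C[C@@H]1[C@@H](C)C(=O)Oc2cc(OC)cc(OC)c21 | intermediate
7 | (3R,4S)-4-isobutyl-5,7-dimethoxy-3-methyl-3-(prop-2-ynyl)chroman-2-one | CC(C)C[C@@H]1[C@@](C)(CC#C)C(=O)Oc2cc(OC)cc(OC)c21 | intermediate
8 | trilithium salt of the ring-opened dibromomethyl ketone (dibromo enolate) | CC(C)C[C@@H](c1c([O-])cc(OC)cc1OC)[C@@](C)(CC#[C-])C([O-])=C(Br)Br.[Li+].[Li+].[Li+] | intermediate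
9 | trilithium ynolate after 1,2-shift of C4 | CC(C)C[C@@H](c1c([O-])cc(OC)cc1OC)[C@@](C)(CC#[C-])C#C[O-].[Li+].[Li+].[Li+] | intermediate
10 | methyl 3-[1-(2-hydroxy-4,6-dimethoxyphenyl)-3-methylbutyl]-3-methylhex-5-ynoate, C1' and C4 as in 29 | CC(C)C[C@@H](c1c(O)cc(OC)cc1OC)[C@@](C)(CC#C)CC(=O)OC | intermediate
11 | methyl 3-methyl-3-[3-methyl-1-(2,4,6-trimethoxyphenyl)butyl]hex-5-ynoate, C1' and C4 as in 29 | CC(C)C[C@@H](c1c(OC)cc(OC)cc1OC)[C@@](C)(CC#C)CC(=O)OC | intermediate
12 | 3,5-dibromoaryl analogue of 11 | CC(C)C[C@@H](c1c(OC)c(Br)c(OC)c(Br)c1OC)[C@@](C)(CC#C)CC(=O)OC | intermediate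
13 | (E)-alkenyl(dicyclohexyl)borane from 12 | CC(C)C[C@@H](c1c(OC)c(Br)c(OC)c(Br)c1OC)[C@@](C)(C/C=C/B(C1CCCCC1)C1CCCCC1)CC(=O)OC | intermediate
14 | methyl 3-[1-(3,5-dibromo-2,4,6-trimethoxyphenyl)-3-methylbutyl]-3-methyl-6-oxohexanoate | CC(C)C[C@@H](c1c(OC)c(Br)c(OC)c(Br)c1OC)[C@@](C)(CCC=O)CC(=O)OC | intermediate
15 | methyl (6E)-3-[1-(dibromotrimethoxyphenyl)-3-methylbutyl]-3,7-dimethyl-8-oxooct-6-enoate | CC(C)C[C@@H](c1c(OC)c(Br)c(OC)c(Br)c1OC)[C@@](C)(CC/C=C(\C)C=O)CC(=O)OC | intermediate
16 | methyl (6E)-3-[1-(dibromotrimethoxyphenyl)-3-methylbutyl]-3,7-dimethylnona-6,8-dienoate | CC(C)C[C@@H](c1c(OC)c(Br)c(OC)c(Br)c1OC)[C@@](C)(CC/C=C(\C)C=C)CC(=O)OC | intermediate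
17 | 2-trifluoroacetyl derivative of 16 (epimers at C5 and enol) | CC(C)C[C@@H](c1c(OC)c(Br)c(OC)c(Br)c1OC)[C@@](C)(CC/C=C(\C)C=C)C(C(=O)OC)C(=O)C(F)(F)F | intermediate
18 | 2-diazo derivative of 16 | CC(C)C[C@@H](c1c(OC)c(Br)c(OC)c(Br)c1OC)[C@@](C)(CC/C=C(\C)C=C)C(=[N+]=[N-])C(=O)OC | intermediate
19 | methyl 2-[1-(dibromotrimethoxyphenyl)-3-methylbutyl]-2,6-dimethyl-6-vinylbicyclo[3.1.0]hexane-1-carboxylate (6-methyl endo, 6-vinyl exo) | CC(C)C[C@@H](c1c(OC)c(Br)c(OC)c(Br)c1OC)[C@@]1(C)CC[C@H]2[C@]1(C(=O)OC)[C@]2(C)C=C | intermediate
20 | 1-hydroxymethyl analogue of 19 | CC(C)C[C@@H](c1c(OC)c(Br)c(OC)c(Br)c1OC)[C@@]1(C)CC[C@H]2[C@]1(CO)[C@]2(C)C=C | intermediate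
21 | 1-carbaldehyde analogue of 19 | CC(C)C[C@@H](c1c(OC)c(Br)c(OC)c(Br)c1OC)[C@@]1(C)CC[C@H]2[C@]1(C=O)[C@]2(C)C=C | intermediate
22 | cis-divinylcyclopropane, methyl (Z)-3-(bicyclohexan-1-yl)acrylate arm on C5, vinyl on C10 | CC(C)C[C@@H](c1c(OC)c(Br)c(OC)c(Br)c1OC)[C@@]1(C)CC[C@H]2[C@]1(/C=C\C(=O)OC)[C@]2(C)C=C | intermediate
23 | hydroazulene diene ester (C5=C6, C9=C10, H1 and H7 trans) | CC(C)C[C@@H](c1c(OC)c(Br)c(OC)c(Br)c1OC)[C@@]1(C)CC[C@H]2C1=C[C@H](C(=O)OC)CC=C2C | intermediate
24 | C7 methyl ketone | CC(C)C[C@@H](c1c(OC)c(Br)c(OC)c(Br)c1OC)[C@@]1(C)CC[C@H]2C1=C[C@H](C(C)=O)CC=C2C | intermediate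
25 | diene carbinol (2-hydroxypropan-2-yl on C7) | CC(C)C[C@@H](c1c(OC)c(Br)c(OC)c(Br)c1OC)[C@@]1(C)CC[C@H]2C1=C[C@H](C(C)(C)O)CC=C2C | intermediate
26 | C9,C10-dihydro carbinol (C10 methyl β) | CC(C)C[C@@H](c1c(OC)c(Br)c(OC)c(Br)c1OC)[C@@]1(C)CC[C@H]2C1=C[C@H](C(C)(C)O)CC[C@H]2C | intermediate
27 | 3,5-dilithioarene lithium alkoxide | CC(C)C[C@@H](c1c(OC)c([Li])c(OC)c([Li])c1OC)[C@@]1(C)CC[C@H]2C1=C[C@H](C(C)(C)O[Li])CC[C@H]2C | intermediate
28 | tri-O-methylmacrocarpal D | CC(C)C[C@@H](c1c(OC)c(C=O)c(OC)c(C=O)c1OC)[C@@]1(C)CC[C@H]2C1=C[C@H](C(C)(C)O)CC[C@H]2C | intermediate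
29 | (-)-macrocarpal D | CC(C)C[C@@H](c1c(O)c(C=O)c(O)c(C=O)c1O)[C@@]1(C)CC[C@H]2C1=C[C@H](C(C)(C)O)CC[C@H]2C | target

Total step count: 20. Longest linear sequence: 20 (the route is fully linear from 1 and 2).

Steps most likely to fail

Risk 1, step 16. The ester that must sit inside the boat raises the barrier. Homolysis of C5-C10 with loss of the alkene geometry, or simple thermal decay, may then overtake the concerted shift and erode C7. The fallback sets out from 21 and takes C7 from a protonation instead of from the alkene geometry. A Horner-Wadsworth-Emmons reaction (trimethyl phosphonoacetate, LiCl, DBU, MeCN) gives the E-enoate F1. With its ester outside, this should rearrange at or below room temperature to the C7-epimeric diene ester F2. LiN(i-Pr)2 in THF at -78 °C then forms the lithium dienolate F3. Kinetic α-protonation with a hindered phenol should come from the β face, because the α face is screened by the C1' branch. This corrects C7 and comes back to the route at 23.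

Risk 2, step 5. Slow addition of the bulky, thermally fragile carbenoid to the neopentyl-type lactone carbonyl, or incomplete migration of the tertiary C4, may stall the homologation. The fallback sets out from 7 and adds C6 by olefination.
- i-Bu2AlH in toluene at -78 °C gives the lactol F4.
- Excess Ph3P=CHOMe (from Ph3PCH2OMe chloride and KN(SiMe3)2) opens it to the phenolic methyl enol ether F5.
- MeI and K2CO3 give the trimethoxyaryl enol ether F6.
- C5H5NH[CrO3Cl] in CH2Cl2 oxidises the enol ether directly to the methyl ester, which comes back to the route at 11.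

Risk 3, step 15. Sluggish addition to the crowded aldehyde and drift of the aldehyde into its retro-Claisen valence isomer may lower both conversion and Z selectivity, and each E alkene later becomes an epimer at C7. The fallback sets out from 21 and obtains the Z geometry from a syn hydrogenation.
- Seyferth-Gilbert homologation with dimethyl (1-diazo-2-oxopropyl)phosphonate and K2CO3 in MeOH is run at room temperature, where the valence isomers interconvert, and gives the terminal alkyne F7.
- Deprotonation with LiN(i-Pr)2 and acylation with ClCO2Me give the alkynoate F8.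
- Semihydrogenation over Pd/CaCO3 poisoned by Pb(OAc)2 with quinoline, stopped after one equivalent of H2, comes back to the route at 22.

Further compounds
F1 | step 16 | E-enoate cis-divinylcyclopropane | CC(C)C[C@@H](c1c(OC)c(Br)c(OC)c(Br)c1OC)[C@@]1(C)CC[C@H]2[C@]1(/C=C/C(=O)OC)[C@]2(C)C=C
F2 | step 16 | C7-epimeric hydroazulene diene ester | CC(C)C[C@@H](c1c(OC)c(Br)c(OC)c(Br)c1OC)[C@@]1(C)CC[C@H]2C1=C[C@@H](C(=O)OC)CC=C2C
F3 | step 16 | lithium dienolate of F2 | CC(C)C[C@@H](c1c(OC)c(Br)c(OC)c(Br)c1OC)[C@@]1(C)CC[C@H]2C1=CC(=C([O-])OC)CC=C2C.[Li+]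
F4 | step 5 | lactol of 7 (anomers) | CC(C)C[C@@H]1[C@@](C)(CC#C)C(O)Oc2cc(OC)cc(OC)c21
F5 | step 5 | phenolic methyl enol ether (E and Z) | CC(C)C[C@@H](c1c(O)cc(OC)cc1OC)[C@@](C)(CC#C)C=COC
F6 | step 5 | trimethoxyaryl methyl enol ether (E and Z) | CC(C)C[C@@H](c1c(OC)cc(OC)cc1OC)[C@@](C)(CC#C)C=COC
F7 | step 15 | 1-ethynyl-6-vinylbicyclo[3.1.0]hexane | CC(C)C[C@@H](c1c(OC)c(Br)c(OC)c(Br)c1OC)[C@@]1(C)CC[C@H]2[C@]1(C#C)[C@]2(C)C=C
F8 | step 15 | methyl alkynoate on C5 | CC(C)C[C@@H](c1c(OC)c(Br)c(OC)c(Br)c1OC)[C@@]1(C)CC[C@H]2[C@]1(C#CC(=O)OC)[C@]2(C)C=C
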